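**Plan**
- Retrosynthesis: the N–CH3 bond and the C1–H/C1=N bonds of the heterocycle are cut first, then ring A at C5–C4a and C8–C8a, and last the naphthalene–CH2 bond of the diene.
- Enabling feature: ring A of the isoquinoline (C4a, C5, C6, C7, C8, C8a) carries OMe at C6 and OH at C8 in a meta relation, a carbon (C1) on C8a that can begin as an acetyl group, and the naphthyl group on C5 next to the C4 side chain on C4a. A 4-aryl-1,1,3-trioxygenated butadiene and an acetyl alkyne deliver exactly this pattern.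
- Forward, two fragments: Stobbe condensation and ring closure build the second naphthalene ring, the bromide is borylated, coupled with a 4-chloro-3-methoxybutenoate and silylated to the diene, so the biaryl bond starts as an aryl–CH2 bond. N-Boc-D-alaninol gives the cyclic sulfamidate, which is opened by an acetylide and acylated to the ynone.
- Ring order: naphthalene, then ring A by Diels–Alder cycloaromatization, then the nitrogen ring by imine condensation.
- Stereochemistry: C3 comes unchanged from D-alaninol; C1 is set trans to it by LiAlH4/AlMe3 reduction of the cyclic imine.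

Key step: step 14

Assumption: the target structure fixes C1 and C3 but gives no descriptor for the C5–naphthyl axis, which should be configurationally stable; compounds 28–36 are therefore carried as the pair of atropisomers the structure covers, to be separated at the end if one is wanted.

**Step 1**
Reactants: 1 2-bromo-5-methoxybenzaldehyde; 2 diethyl succinate
Product: 3 (E)-4-(2-bromo-5-methoxyphenyl)-3-(ethoxycarbonyl)but-3-enoic acid
Conditions: NaOEt, EtOH, reflux; then aq HCl
Reagents that add atoms: none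
Why: Stobbe condensation, in which aldol addition of the succinate enolate, lactonization and base-induced ring opening should give the half-ester with the aryl group trans to the conjugated ester (E), the geometry needed for the next ring closure.

**Step 2**
Reactants: 3 (E)-4-(2-bromo-5-methoxyphenyl)-3-(ethoxycarbonyl)but-3-enoic acid
Product: 5 ethyl 4-acetoxy-8-bromo-5-methoxynaphthalene-2-carboxylate, via naphthol 4 (not isolated)
Conditions: Ac2O, NaOAc, 140 °C
Reagents that add atoms: acetic anhydride, CC(=O)OC(C)=O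
Why: Second stage of the Stobbe naphthalene synthesis, an intramolecular Friedel–Crafts acylation by the activated acid at the only free ortho position (the other is blocked by bromine), after which naphthol 4 is acetylated in the flask.

**Step 3**
Reactants: 5 ethyl 4-acetoxy-8-bromo-5-methoxynaphthalene-2-carboxylate
Product: 7 ethyl 8-bromo-4,5-dimethoxynaphthalene-2-carboxylate, via potassium naphtholate 6 (not isolated)
Conditions: K2CO3, EtOH, 25 °C; then MeI, 40 °C
Reagents that add atoms: iodomethane, CI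
Why: Ethanolysis of the aryl acetate under carbonate leaves the naphthol as its potassium salt 6, which undergoes Williamson O-methylation in the same pot; ethanol as solvent keeps the ethyl ester unchanged.

**Step 4**
Reactants: 7 ethyl 8-bromo-4,5-dimethoxynaphthalene-2-carboxylate
Product: 8 (8-bromo-4,5-dimethoxynaphthalen-2-yl)methanol
Conditions: i-Bu2AlH, CH2Cl2, −78 → 0 °C; aq potassium sodium tartrate
Reagents that add atoms: none
Why: Hydride reduction of the ester to the primary alcohol, which should leave the aryl bromide and the methyl ethers untouched at low temperature.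

**Step 5**
Reactants: 8 (8-bromo-4,5-dimethoxynaphthalen-2-yl)methanol
Product: 10 1-bromo-4,5-dimethoxy-7-methylnaphthalene, via benzylic mesylate 9 (not isolated)
Conditions: MsCl, Et3N, THF, 0 °C; then LiEt3BH, 0 → 25 °C
Reagents that add atoms: none
Why: Sulfonylation and SN2 hydride displacement of the benzylic mesylate (deoxygenation), under which an aryl bromide is not reduced.

**Step 6**
Reactants: 10 1-bromo-4,5-dimethoxy-7-methylnaphthalene
Product: 11 2-(4,5-dimethoxy-7-methylnaphthalen-1-yl)-4,4,5,5-tetramethyl-1,3,2-dioxaborolane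
Conditions: B2pin2, Pd(dppf)Cl2 (3 mol %), KOAc, 1,4-dioxane, 90 °C
Reagents that add atoms: bis(pinacolato)diboron, CC1(C)OB(OC1(C)C)B1OC(C)(C)C(C)(C)O1
Why: Miyaura borylation (oxidative addition of zerovalent palladium into Ar–Br, acetate-assisted transmetalation, reductive elimination), chosen because the pinacol ester resists protodeboronation better than the free boronic acid of this electron-rich ring.

**Step 7**
Reactants: 11 2-(4,5-dimethoxy-7-methylnaphthalen-1-yl)-4,4,5,5-tetramethyl-1,3,2-dioxaborolane; 12 methyl (E)-4-chloro-3-methoxybut-2-enoate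
Product: 13 methyl (E)-4-(4,5-dimethoxy-7-methylnaphthalen-1-yl)-3-methoxybut-2-enoate
Conditions: Pd(PPh3)4 (5 mol %), K3PO4, THF–H2O, 60 °C
Reagents that add atoms: none
Why: Suzuki–Miyaura allyl–aryl coupling, in which zerovalent palladium ionizes the allylic C–Cl bond to a π-allyl complex and the aryl group is expected to be delivered to the unsubstituted CH2 terminus, keeping the push–pull enoate intact.

**Step 8**
Reactants: 13 methyl (E)-4-(4,5-dimethoxy-7-methylnaphthalen-1-yl)-3-methoxybut-2-enoate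
Product: 15 {[(3Z)-4-(4,5-dimethoxy-7-methylnaphthalen-1-yl)-1,3-dimethoxybuta-1,3-dien-1-yl]oxy}trimethylsilane, via lithium dienolate 14 (not isolated)
Conditions: LDA, THF, −78 °C; then Me3SiCl, −78 → 0 °C; used crude
Reagents that add atoms: chlorotrimethylsilane, C[Si](C)(C)Cl
Why: γ-Deprotonation of the vinylogous carbonate (the CH2 is benzylic and vinylogously activated) and O-silylation of the dienolate, the standard preparation of methyl trimethylsilyl vinylketene acetals; the aryl group should settle trans to C2, and a double-bond isomer of 13 would converge on the same dienolate.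

**Step 9**
Reactants: 16 tert-butyl (R)-(1-hydroxypropan-2-yl)carbamate (N-Boc-D-alaninol)
Product: 17 tert-butyl (4R)-4-methyl-1,2,3-oxathiazolidine-3-carboxylate 2-oxide (both sulfur epimers)
Conditions: SOCl2, pyridine, MeCN, −40 → 0 °C
Reagents that add atoms: thionyl chloride, O=S(Cl)Cl
Why: Cyclic sulfamidite formation from an N-Boc 1,2-amino alcohol, which involves only O–S and N–S bond formation and leaves the stereocenter untouched.

**Step 10**
Reactants: 17 tert-butyl (4R)-4-methyl-1,2,3-oxathiazolidine-3-carboxylate 2-oxide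
Product: 18 tert-butyl (4R)-4-methyl-1,2,3-oxathiazolidine-3-carboxylate 2,2-dioxide
Conditions: RuCl3·xH2O (1 mol %), NaIO4, MeCN–H2O, 0 °C
Reagents that add atoms: sodium periodate, [Na+].[O-]I(=O)(=O)=O
Why: RuO4-catalysed oxidation at sulfur with periodate as terminal oxidant, the usual way from cyclic sulfamidites to sulfamidates.

**Step 11**
Reactants: 18 tert-butyl (4R)-4-methyl-1,2,3-oxathiazolidine-3-carboxylate 2,2-dioxide; 19 ethynyltrimethylsilane
Product: 22 tert-butyl (R)-[5-(trimethylsilyl)pent-4-yn-2-yl]carbamate, via lithium silylacetylide 20 (not isolated), via lithium N-sulfamate 21 (not isolated)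
Conditions: 19, n-BuLi, THF, −78 °C; then 18, −78 → 25 °C; then 1 M aq HCl, 25 °C
Reagents that add atoms: none
Why: SN2 opening of the cyclic sulfamidate at the primary C–O carbon by the acetylide, then acid hydrolysis of the N-sulfamate; the stereocenter is not the reacting carbon, so R is retained.

**Step 12**
Reactants: 22 tert-butyl (R)-[5-(trimethylsilyl)pent-4-yn-2-yl]carbamate
Product: 23 tert-butyl (R)-pent-4-yn-2-ylcarbamate
Conditions: K2CO3, MeOH, 25 °C
Reagents that add atoms: none
Why: Methoxide-mediated protodesilylation of the alkynylsilane, which leaves the carbamate unaffected.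

**Step 13**
Reactants: 23 tert-butyl (R)-pent-4-yn-2-ylcarbamate
Product: 26 tert-butyl (R)-(6-oxohept-4-yn-2-yl)carbamate, via dilithiated alkynyl carbamate 24 (not isolated), via tetrahedral adduct 25 (not isolated)
Conditions: n-BuLi (2.1 equiv), THF, −78 °C; MeC(O)N(OMe)Me, −78 → −20 °C; inverse quench into cold 1 M aq HCl
Reagents that add atoms: N-methoxy-N-methylacetamide, CON(C)C(C)=O
Why: Weinreb ketone synthesis on the N,C-dianion, where the chelated adduct 25 prevents over-addition and the acidic inverse quench protonates the released N,O-dimethylhydroxylamine before it can add to the ynone.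

**Step 14**
Reactants: 15 {[(3Z)-4-(4,5-dimethoxy-7-methylnaphthalen-1-yl)-1,3-dimethoxybuta-1,3-dien-1-yl]oxy}trimethylsilane; 26 tert-butyl (R)-(6-oxohept-4-yn-2-yl)carbamate
Product: 29 tert-butyl (R)-{1-[2-acetyl-3-hydroxy-5-methoxy-6-(4,5-dimethoxy-7-methylnaphthalen-1-yl)phenyl]propan-2-yl}carbamate, via cyclohexadiene cycloadduct 27 (not isolated), via aryl trimethylsilyl ether 28 (not isolated)
Conditions: 15 (2 equiv), toluene, 25 → 100 °C, sealed tube; then 1 M aq HCl–THF, 0 °C
Reagents that add atoms: none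
Why: The naphthyl-bearing diene terminus (future C5) bonds to the ynone β-carbon (future C4a) while the acetal carbon (future C8) bonds to the α-carbon (future C8a), in a strongly asynchronous [4+2] cycloaddition of the type known for 1,1,3-trioxygenated butadienes with acetylenic ketones; a stepwise Michael addition and ring closure would lead to the same adduct 27. Ring A closes as a six-membered carbocycle in an intermolecular [4+2] mode, forming C5–C4a and C8–C8a together. 1,4-Elimination of methanol (C8–OMe and C5–H) should aromatize 27 to silyl ether 28, and dilute acid frees the phenol, which is held by a hydrogen bond to the acetyl group. No stereocenter is created, C3 is a spectator, and the biaryl axis forms without control. The step needs regioselectivity, secured by the matched polarization of the diene (oxygen donors at C8 and C6) and the ynone (acetyl acceptor), and it needs loss of methoxide and not silanolate from the ketal carbon, the usual course for methyl trimethylsilyl ketene acetals. The real demand is steric, since the naphthyl-bearing terminus meets a disubstituted alkyne carbon, hence the excess of diene and heating in a sealed tube.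

**Step 15**
Reactants: 29 tert-butyl (R)-{1-[2-acetyl-3-hydroxy-5-methoxy-6-(4,5-dimethoxy-7-methylnaphthalen-1-yl)phenyl]propan-2-yl}carbamate
Product: 30 tert-butyl (R)-{1-[2-acetyl-3-(benzyloxy)-5-methoxy-6-(4,5-dimethoxy-7-methylnaphthalen-1-yl)phenyl]propan-2-yl}carbamate
Conditions: BnBr, K2CO3, DMF, 50 °C
Reagents that add atoms: benzyl bromide, BrCc1ccccc1
Why: Williamson benzylation of the chelated phenol (K2CO3 does not alkylate the carbamate N–H), so that the later imine reduction and N-methylation are not disturbed by a free C8 hydroxyl.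

**Step 16**
Reactants: 30 tert-butyl (R)-{1-[2-acetyl-3-(benzyloxy)-5-methoxy-6-(4,5-dimethoxy-7-methylnaphthalen-1-yl)phenyl]propan-2-yl}carbamate
Product: 32 (3R)-8-(benzyloxy)-5-(4,5-dimethoxy-7-methylnaphthalen-1-yl)-6-methoxy-1,3-dimethyl-3,4-dihydroisoquinoline, via amino ketone hydrochloride 31 (not isolated)
Conditions: 4 M HCl in 1,4-dioxane, 0 → 25 °C; then Et3N, 4 Å MS, toluene, 60 °C
Reagents that add atoms: none
Why: Acidolysis of the Boc group and intramolecular ketone–amine condensation to the six-membered cyclic imine (the compound class otherwise reached by Bischler–Napieralski cyclization), under which C3 cannot epimerize.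

**Step 17**
Reactants: 32 (3R)-8-(benzyloxy)-5-(4,5-dimethoxy-7-methylnaphthalen-1-yl)-6-methoxy-1,3-dimethyl-3,4-dihydroisoquinoline
Product: 33 (1R,3R)-8-(benzyloxy)-5-(4,5-dimethoxy-7-methylnaphthalen-1-yl)-6-methoxy-1,3-dimethyl-1,2,3,4-tetrahydroisoquinoline
Conditions: AlMe3, then LiAlH4, THF, −78 → 0 °C
Reagents that add atoms: none
Why: Substrate-controlled hydride reduction of the imine, the known trans-selective LiAlH4/AlMe3 reduction of 1,3-dimethyl-3,4-dihydroisoquinolines: Me3Al on nitrogen pushes the 3-methyl group pseudoaxial and axial hydride delivery places H-1 cis to it, which makes the two methyl groups trans (1R from 3R).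

**Step 18**
Reactants: 33 (1R,3R)-8-(benzyloxy)-5-(4,5-dimethoxy-7-methylnaphthalen-1-yl)-6-methoxy-1,3-dimethyl-1,2,3,4-tetrahydroisoquinoline
Product: 35 (1R,3R)-8-(benzyloxy)-5-(4,5-dimethoxy-7-methylnaphthalen-1-yl)-6-methoxy-1,2,3-trimethyl-1,2,3,4-tetrahydroisoquinoline, via methyleneiminium acetate 34 (not isolated)
Conditions: 37% aq CH2O, NaBH(OAc)3, AcOH, ClCH2CH2Cl, 25 °C
Reagents that add atoms: formaldehyde, C=O
Why: Reductive amination of the secondary amine through iminium ion 34, with the benzyl ether keeping formaldehyde from reacting at the otherwise phenol-activated C7.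

**Step 19**
Reactants: 35 (1R,3R)-8-(benzyloxy)-5-(4,5-dimethoxy-7-methylnaphthalen-1-yl)-6-methoxy-1,2,3-trimethyl-1,2,3,4-tetrahydroisoquinoline
Product: 36 ancistrocongoline B, (1R,3R)-5-(4,5-dimethoxy-7-methylnaphthalen-1-yl)-6-methoxy-1,2,3-trimethyl-1,2,3,4-tetrahydroisoquinolin-8-ol
Conditions: H2 (1 atm), 10% Pd/C, MeOH–EtOAc, 25 °C
Reagents that add atoms: none
Why: Hydrogenolysis of the benzyl aryl ether, which should be much faster than any cleavage of the tertiary benzylic C1–N bond and leaves the methyl ethers and the naphthalene intact.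

**Compound list**
1 | 2-bromo-5-methoxybenzaldehyde | COc1ccc(Br)c(C=O)c1 | starting material
2 | diethyl succinate | CCOC(=O)CCC(=O)OCC | starting material
3 | (E)-4-(2-bromo-5-methoxyphenyl)-3-(ethoxycarbonyl)but-3-enoic acid | CCOC(=O)/C(CC(=O)O)=C/c1cc(OC)ccc1Br | intermediate
4 | ethyl 8-bromo-4-hydroxy-5-methoxynaphthalene-2-carboxylate (formed in the flask) | CCOC(=O)c1cc(O)c2c(OC)ccc(Br)c2c1 | intermediate
5 | ethyl 4-acetoxy-8-bromo-5-methoxynaphthalene-2-carboxylate | CCOC(=O)c1cc(OC(C)=O)c2c(OC)ccc(Br)c2c1 | intermediate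
6 | potassium 5-bromo-3-(ethoxycarbonyl)-8-methoxynaphthalen-1-olate (formed in the flask) | CCOC(=O)c1cc([O-])c2c(OC)ccc(Br)c2c1.[K+] | intermediate
7 | ethyl 8-bromo-4,5-dimethoxynaphthalene-2-carboxylate | CCOC(=O)c1cc(OC)c2c(OC)ccc(Br)c2c1 | intermediate
8 | (8-bromo-4,5-dimethoxynaphthalen-2-yl)methanol | OCc1cc(OC)c2c(OC)ccc(Br)c2c1 | intermediate
9 | (8-bromo-4,5-dimethoxynaphthalen-2-yl)methyl methanesulfonate (formed in the flask) | CS(=O)(=O)OCc1cc(OC)c2c(OC)ccc(Br)c2c1 | intermediate
10 | 1-bromo-4,5-dimethoxy-7-methylnaphthalene | Brc1ccc(OC)c2c(OC)cc(C)cc12 | intermediate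
11 | 2-(4,5-dimethoxy-7-methylnaphthalen-1-yl)-4,4,5,5-tetramethyl-1,3,2-dioxaborolane | CC1(C)OB(OC1(C)C)c1ccc(OC)c2c(OC)cc(C)cc12 | intermediate
12 | methyl (E)-4-chloro-3-methoxybut-2-enoate | COC(=O)/C=C(/OC)CCl | starting material
13 | methyl (E)-4-(4,5-dimethoxy-7-methylnaphthalen-1-yl)-3-methoxybut-2-enoate | COC(=O)/C=C(/OC)Cc1ccc(OC)c2c(OC)cc(C)cc12 | intermediate
14 | lithium (3Z)-4-(4,5-dimethoxy-7-methylnaphthalen-1-yl)-1,3-dimethoxybuta-1,3-dien-1-olate (formed in the flask) | COC([O-])=C/C(OC)=C/c1ccc(OC)c2c(OC)cc(C)cc12.[Li+] | intermediate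
15 | {[(3Z)-4-(4,5-dimethoxy-7-methylnaphthalen-1-yl)-1,3-dimethoxybuta-1,3-dien-1-yl]oxy}trimethylsilane (ketene acetal geometry of no consequence) | COC(O[Si](C)(C)C)=C/C(OC)=C/c1ccc(OC)c2c(OC)cc(C)cc12 | intermediate
16 | tert-butyl (R)-(1-hydroxypropan-2-yl)carbamate (N-Boc-D-alaninol) | C[C@@H](NC(=O)OC(C)(C)C)CO | starting material
17 | tert-butyl (4R)-4-methyl-1,2,3-oxathiazolidine-3-carboxylate 2-oxide | C[C@@H]1COS(=O)N1C(=O)OC(C)(C)C | intermediate
18 | tert-butyl (4R)-4-methyl-1,2,3-oxathiazolidine-3-carboxylate 2,2-dioxide | C[C@@H]1COS(=O)(=O)N1C(=O)OC(C)(C)C | intermediate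
19 | ethynyltrimethylsilane | C#C[Si](C)(C)C | starting material
20 | lithium (trimethylsilyl)acetylide (formed in the flask) | [Li+].[C-]#C[Si](C)(C)C | intermediate
21 | lithium (R)-N-(tert-butoxycarbonyl)-N-[5-(trimethylsilyl)pent-4-yn-2-yl]sulfamate (formed in the flask) | C[C@H](CC#C[Si](C)(C)C)N(C(=O)OC(C)(C)C)S(=O)(=O)[O-].[Li+] | intermediate
22 | tert-butyl (R)-[5-(trimethylsilyl)pent-4-yn-2-yl]carbamate | C[C@H](CC#C[Si](C)(C)C)NC(=O)OC(C)(C)C | intermediate
23 | tert-butyl (R)-pent-4-yn-2-ylcarbamate | C#CC[C@@H](C)NC(=O)OC(C)(C)C | intermediate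
24 | N,C-dilithiated tert-butyl (R)-pent-4-yn-2-ylcarbamate (formed in the flask) | [Li+].[Li+].[C-]#CC[C@@H](C)[N-]C(=O)OC(C)(C)C | intermediate
25 | dilithium salt of the N-methoxy-N-methyl hemiaminal adduct (formed in the flask) | CON(C)C(C)([O-])C#CC[C@@H](C)[N-]C(=O)OC(C)(C)C.[Li+].[Li+] | intermediate
26 | tert-butyl (R)-(6-oxohept-4-yn-2-yl)carbamate | CC(=O)C#CC[C@@H](C)NC(=O)OC(C)(C)C | intermediate
27 | tert-butyl (R)-{1-[2-acetyl-3,5-dimethoxy-6-(4,5-dimethoxy-7-methylnaphthalen-1-yl)-3-(trimethylsilyloxy)cyclohexa-1,4-dien-1-yl]propan-2-yl}carbamate (formed in the flask) | CC(=O)C1=C(C[C@@H](C)NC(=O)OC(C)(C)C)C(c2ccc(OC)c3c(OC)cc(C)cc23)C(OC)=CC1(OC)O[Si](C)(C)C | intermediate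
28 | tert-butyl (R)-{1-[2-acetyl-5-methoxy-6-(4,5-dimethoxy-7-methylnaphthalen-1-yl)-3-(trimethylsilyloxy)phenyl]propan-2-yl}carbamate (formed in the flask) | CC(=O)c1c(O[Si](C)(C)C)cc(OC)c(-c2ccc(OC)c3c(OC)cc(C)cc23)c1C[C@@H](C)NC(=O)OC(C)(C)C | intermediate
29 | tert-butyl (R)-{1-[2-acetyl-3-hydroxy-5-methoxy-6-(4,5-dimethoxy-7-methylnaphthalen-1-yl)phenyl]propan-2-yl}carbamate | CC(=O)c1c(O)cc(OC)c(-c2ccc(OC)c3c(OC)cc(C)cc23)c1C[C@@H](C)NC(=O)OC(C)(C)C | intermediate
30 | tert-butyl (R)-{1-[2-acetyl-3-(benzyloxy)-5-methoxy-6-(4,5-dimethoxy-7-methylnaphthalen-1-yl)phenyl]propan-2-yl}carbamate | CC(=O)c1c(OCc2ccccc2)cc(OC)c(-c2ccc(OC)c3c(OC)cc(C)cc23)c1C[C@@H](C)NC(=O)OC(C)(C)C | intermediate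
31 | (R)-1-[2-acetyl-3-(benzyloxy)-5-methoxy-6-(4,5-dimethoxy-7-methylnaphthalen-1-yl)phenyl]propan-2-aminium chloride (formed in the flask) | CC(=O)c1c(OCc2ccccc2)cc(OC)c(-c2ccc(OC)c3c(OC)cc(C)cc23)c1C[C@@H](C)[NH3+].[Cl-] | intermediate
32 | (3R)-8-(benzyloxy)-5-(4,5-dimethoxy-7-methylnaphthalen-1-yl)-6-methoxy-1,3-dimethyl-3,4-dihydroisoquinoline | COc1cc(OCc3ccccc3)c2c(c1-c1ccc(OC)c3c(OC)cc(C)cc13)C[C@@H](C)N=C2C | intermediate
33 | (1R,3R)-8-(benzyloxy)-5-(4,5-dimethoxy-7-methylnaphthalen-1-yl)-6-methoxy-1,3-dimethyl-1,2,3,4-tetrahydroisoquinoline | COc1cc(OCc3ccccc3)c2c(c1-c1ccc(OC)c3c(OC)cc(C)cc13)C[C@@H](C)N[C@@H]2C | intermediate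
34 | (1R,3R)-8-(benzyloxy)-5-(4,5-dimethoxy-7-methylnaphthalen-1-yl)-6-methoxy-1,3-dimethyl-2-methylidene-1,2,3,4-tetrahydroisoquinolin-2-ium acetate (formed in the flask) | COc1cc(OCc3ccccc3)c2c(c1-c1ccc(OC)c3c(OC)cc(C)cc13)C[C@@H](C)[N+](=C)[C@@H]2C.CC(=O)[O-] | intermediate
35 | (1R,3R)-8-(benzyloxy)-5-(4,5-dimethoxy-7-methylnaphthalen-1-yl)-6-methoxy-1,2,3-trimethyl-1,2,3,4-tetrahydroisoquinoline | COc1cc(OCc3ccccc3)c2c(c1-c1ccc(OC)c3c(OC)cc(C)cc13)C[C@@H](C)N(C)[C@@H]2C | intermediate
36 | ancistrocongoline B, (1R,3R)-5-(4,5-dimethoxy-7-methylnaphthalen-1-yl)-6-methoxy-1,2,3-trimethyl-1,2,3,4-tetrahydroisoquinolin-8-ol | COc1cc(O)c2c(c1-c1ccc(OC)c3c(OC)cc(C)cc13)C[C@@H](C)N(C)[C@@H]2C | target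

**Step count**
Total: 19 steps. Longest linear sequence: 14 steps (steps 1–8, 14–19); the amine branch (steps 9–13) joins at step 14.

**Steps most likely to fail**

Step 14. The cycloaddition may be slowed so much by the naphthyl group on the diene terminus and the disubstituted alkyne carbon that desilylation of 15 back to ester 13, or silyl transfer to the carbamate N–H, uses up the diene first. The fallback closes ring A by the same cycloaromatization with an unhindered diene and attaches the naphthalene afterwards by biaryl coupling. It sets out from ynone 26: the parent diene 1,3-dimethoxy-1-(trimethylsilyloxy)buta-1,3-diene F1, made from commercial methyl (E)-3-methoxybut-2-enoate as in step 8, should give tert-butyl (R)-[1-(2-acetyl-3-hydroxy-5-methoxyphenyl)propan-2-yl]carbamate F2. The operations of steps 15–18 would then lead through tert-butyl (R)-{1-[2-acetyl-3-(benzyloxy)-5-methoxyphenyl]propan-2-yl}carbamate F3, (3R)-8-(benzyloxy)-6-methoxy-1,3-dimethyl-3,4-dihydroisoquinoline F4 and (1R,3R)-8-(benzyloxy)-6-methoxy-1,3-dimethyl-1,2,3,4-tetrahydroisoquinoline F5 to (1R,3R)-8-(benzyloxy)-6-methoxy-1,2,3-trimethyl-1,2,3,4-tetrahydroisoquinoline F6. Bromination of the protonated amine with NBS (CF3CO2H, CH2Cl2, 0 °C) should go to C5, para to the benzyloxy group and less crowded than C7, to give (1R,3R)-8-(benzyloxy)-5-bromo-6-methoxy-1,2,3-trimethyl-1,2,3,4-tetrahydroisoquinoline F7. A Suzuki–Miyaura coupling of F7 with boronate 11 (Pd(PPh3)4, K3PO4, toluene–H2O, 100 °C) comes back to the route at 35.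

Step 7. Protodeboronation of the electron-rich, peri-hindered boronate may outrun transmetalation, or the aryl group may be delivered to the wrong end of the allyl unit. The fallback sets out from bromide 10 and replaces steps 6 and 7 by a classical β-keto ester route. Palladium-catalysed α-arylation of the Reformatsky reagent BrZnCH2CO2t-Bu (Pd(dba)2, P(t-Bu)3, THF) should give tert-butyl (4,5-dimethoxy-7-methylnaphthalen-1-yl)acetate F8. Acidolysis (CF3CO2H, CH2Cl2, 0 °C) gives (4,5-dimethoxy-7-methylnaphthalen-1-yl)acetic acid F9. Chain extension through the acyl imidazole with the magnesium salt of monomethyl malonate gives methyl 4-(4,5-dimethoxy-7-methylnaphthalen-1-yl)-3-oxobutanoate F10. Enol O-methylation with HC(OMe)3 and catalytic H2SO4 in MeOH comes back to the route at 13.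

Step 17. Facial selectivity of hydride delivery may be poor, leaving cis (1S,3R) material that is hard to remove. The fallback sets out from imine 32 and puts the N-methyl group on first: MeI in acetone should give (3R)-8-(benzyloxy)-5-(4,5-dimethoxy-7-methylnaphthalen-1-yl)-6-methoxy-1,2,3-trimethyl-3,4-dihydroisoquinolin-2-ium iodide F11. Its covalently bound N-methyl group enforces the pseudoaxial 3-methyl group by allylic 1,2-strain, so NaBH4 in MeOH at −78 °C should deliver hydride axially to the trans product. This replaces steps 17 and 18 and comes back to the route at 35.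

**Further compounds**
F1 | step 14 | 1,3-dimethoxy-1-(trimethylsilyloxy)buta-1,3-diene | COC(O[Si](C)(C)C)=CC(OC)=C
F2 | step 14 | tert-butyl (R)-[1-(2-acetyl-3-hydroxy-5-methoxyphenyl)propan-2-yl]carbamate | CC(=O)c1c(O)cc(OC)cc1C[C@@H](C)NC(=O)OC(C)(C)C
F3 | step 14 | tert-butyl (R)-{1-[2-acetyl-3-(benzyloxy)-5-methoxyphenyl]propan-2-yl}carbamate | CC(=O)c1c(OCc2ccccc2)cc(OC)cc1C[C@@H](C)NC(=O)OC(C)(C)C
F4 | step 14 | (3R)-8-(benzyloxy)-6-methoxy-1,3-dimethyl-3,4-dihydroisoquinoline | COc1cc(OCc3ccccc3)c2c(c1)C[C@@H](C)N=C2C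
F5 | step 14 | (1R,3R)-8-(benzyloxy)-6-methoxy-1,3-dimethyl-1,2,3,4-tetrahydroisoquinoline | COc1cc(OCc3ccccc3)c2c(c1)C[C@@H](C)N[C@@H]2C
F6 | step 14 | (1R,3R)-8-(benzyloxy)-6-methoxy-1,2,3-trimethyl-1,2,3,4-tetrahydroisoquinoline | COc1cc(OCc3ccccc3)c2c(c1)C[C@@H](C)N(C)[C@@H]2C
F7 | step 14 | (1R,3R)-8-(benzyloxy)-5-bromo-6-methoxy-1,2,3-trimethyl-1,2,3,4-tetrahydroisoquinoline | COc1cc(OCc3ccccc3)c2c(c1Br)C[C@@H](C)N(C)[C@@H]2C
F8 | step 7 | tert-butyl (4,5-dimethoxy-7-methylnaphthalen-1-yl)acetate | CC(C)(C)OC(=O)Cc1ccc(OC)c2c(OC)cc(C)cc12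
F9 | step 7 | (4,5-dimethoxy-7-methylnaphthalen-1-yl)acetic acid | OC(=O)Cc1ccc(OC)c2c(OC)cc(C)cc12
F10 | step 7 | methyl 4-(4,5-dimethoxy-7-methylnaphthalen-1-yl)-3-oxobutanoate | COC(=O)CC(=O)Cc1ccc(OC)c2c(OC)cc(C)cc12
F11 | step 17 | (3R)-8-(benzyloxy)-5-(4,5-dimethoxy-7-methylnaphthalen-1-yl)-6-methoxy-1,2,3-trimethyl-3,4-dihydroisoquinolin-2-ium iodide | COc1cc(OCc3ccccc3)c2c(c1-c1ccc(OC)c3c(OC)cc(C)cc13)C[C@@H](C)[N+](C)=C2C.[I-]
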